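The ester C-O bond at C1' is cut first. Next come three bonds of quinone ring A: C3-C4 (the ring CH to the carbonyl carbon on ring B), C1-C2 and C1-C8a. Last are the C1'-ethynyl bond and the C2'=C3' alkene of the side chain.
Enabling feature: ring A has its oxygens para at C1 and C4, hydrogen at C3 and its only carbon substituent at C2, and it shares C4a-C8a with the 5,8-dioxygenated ring B. An aryl(methoxy)carbene complex of Cr(CO)5 (C4, C4a, C8a, ring B), a terminal alkyne (C3-H, C2-R) and one CO ligand (C1) assemble exactly this pattern in one benzannulation.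
Forward: ring B is bought as hydroquinone and turned into the carbene complex (steps 1-2). The chain is joined by cross-metathesis and ethynylation, then resolved and silylated (steps 3-6). Ring A arises in step 7 with the whole side chain in place and is oxidised to the quinone in the same flask. Desilylation, esterification and acetal removal finish the route (steps 8-10).
Stereochemistry: C1' (R) comes from a lipase kinetic resolution of the racemic enynol and is not touched again. The acyl centre (R) comes from bought (R)-2-methylbutanoic acid, and the E-alkene from the metathesis.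
Because C5 and C8 of ring B carry the same group, either orientation of the alkyne would end in the same quinone, so the ring construction is regioconvergent.

Key step: step 7

Assumption: (R)-2-methylbutanoic acid is bought as the single enantiomer. The naphthazarin is written as the tautomer of the given SMILES (side chain on the quinone ring), the tautomers being in fast equilibrium.

Step 1
Reactants: 1 hydroquinone (benzene-1,4-diol)
Product: 2 1,4-bis(methoxymethoxy)benzene
Conditions: NaH, MeOCH2Cl, DMF, 0 °C to rt
Reagents that add atoms: chloromethyl methyl ether, COCCl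
Why: Williamson-type O-alkylation of the bis-phenoxide with the reactive α-chloro ether gives the bis-acetal, which later directs the lithiation and masks the phenols in a form removable without strong acid.

Step 2
Reactants: 2 1,4-bis(methoxymethoxy)benzene
Product: 5 pentacarbonyl{[2,5-bis(methoxymethoxy)phenyl](methoxy)methylidene}chromium, via aryllithium 3 (not isolated), via lithium acyl chromate 4 (not isolated)
Conditions: n-BuLi, THF, 0 °C; Cr(CO)6, 0 °C to rt; solvent change; Me3OBF4, CH2Cl2, 0 °C to rt
Reagents that add atoms: hexacarbonylchromium Cr(CO)6, [Cr].[C-]#[O+].[C-]#[O+].[C-]#[O+].[C-]#[O+].[C-]#[O+].[C-]#[O+]; trimethyloxonium tetrafluoroborate Me3OBF4, C[O+](C)C.F[B-](F)(F)F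
Why: Directed ortho-lithiation (all four ring hydrogens of 2 are equivalent) followed by the Fischer carbene synthesis, that is addition of the aryllithium to a CO ligand of Cr(CO)6 and O-methylation of the acyl chromate with a Meerwein salt, is the standard entry to aryl(methoxy)carbene complexes.

Step 3
Reactants: 6 2-methylbut-3-en-2-ol; 7 (E)-but-2-enal (crotonaldehyde, excess)
Product: 8 (E)-4-hydroxy-4-methylpent-2-enal
Conditions: second-generation Hoveyda-Grubbs catalyst (3 mol %), CH2Cl2, 40 °C
Reagents that add atoms: none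
Why: Olefin cross-metathesis between an unprotected tertiary allylic alcohol and an enal, both slow to homodimerise, is driven by loss of propene and should give the E-enal under thermodynamic control.

Step 4
Reactants: 8 (E)-4-hydroxy-4-methylpent-2-enal
Product: 9 racemic (E)-2-methylhept-3-en-6-yne-2,5-diol
Conditions: HC≡CMgBr (2.5 equiv), THF, -78 to 0 °C; aq NH4Cl
Reagents that add atoms: ethynylmagnesium bromide, C#C[Mg]Br
Why: Grignard 1,2-addition of the hard alkynyl nucleophile to the enal, after the first equivalent has deprotonated the tertiary alcohol, gives the carbinol as the racemate.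

Step 5
Reactants: 9 racemic (E)-2-methylhept-3-en-6-yne-2,5-diol
Product: 10 (3E,5R)-2-methylhept-3-en-6-yne-2,5-diol
Conditions: immobilised Candida antarctica lipase B, vinyl acetate, t-BuOMe, 30 °C, run slightly past half conversion; chromatography
Reagents that add atoms: none
Why: In this lipase kinetic resolution by irreversible transesterification, the Kazlauskas rule puts the slim ethynyl group in the medium pocket and the alkenyl chain in the large one, so the S alcohol should be acetylated and the R alcohol 10 left behind, the tertiary alcohol being no substrate for the enzyme.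

Step 6
Reactants: 10 (3E,5R)-2-methylhept-3-en-6-yne-2,5-diol
Product: 11 (3E,5R)-5-[(tert-butyldimethylsilyl)oxy]-2-methylhept-3-en-6-yn-2-ol
Conditions: t-BuMe2SiCl (1.1 equiv), imidazole, CH2Cl2, 0 °C to rt
Reagents that add atoms: tert-butyldimethylsilyl chloride, CC(C)(C)[Si](C)(C)Cl
Why: Imidazole-promoted silylation with the bulky chlorosilane is selective for the secondary over the tertiary alcohol and turns the propargylic oxygen into a non-leaving group without touching C5.

Step 7
Reactants: 5 pentacarbonyl{[2,5-bis(methoxymethoxy)phenyl](methoxy)methylidene}chromium; 11 (3E,5R)-5-[(tert-butyldimethylsilyl)oxy]-2-methylhept-3-en-6-yn-2-ol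
Product: 14 2-[(1R,2E)-1-(tert-butyldimethylsilyloxy)-4-hydroxy-4-methylpent-2-en-1-yl]-5,8-bis(methoxymethoxy)naphthalene-1,4-dione, via tricarbonylchromium naphthol complex 12 (not isolated), via free 4-methoxy-1-naphthol 13 (not isolated)
Conditions: 5 (1.2 equiv), degassed THF (0.2 M), 55 °C, Ar; then (NH4)2Ce(NO3)6, MeCN-H2O, 0 °C
Reagents that add atoms: water, O
Why: Dötz benzannulation with oxidative work-up: loss of one cis CO ligand from 5 lets the alkyne bind, its unsubstituted carbon bonds to the carbene carbon (new C3-C4 bond), the vinylcarbene so formed takes up a CO ligand at the substituted alkyne carbon (new C1-C2 bond), and the chromium-bound dienylketene closes onto the free ortho carbon of the arene (new C1-C8a bond) and tautomerises to the naphthol complex 12. The closest known reaction type is the benzannulation of (2,5-dimethoxyphenyl)(methoxy)carbene Cr(CO)5 complexes with terminal alkynes, and of aryl carbene complexes with propargylic silyl ethers, followed by (NH4)2Ce(NO3)6 oxidation to 5,8-dialkoxy-1,4-naphthoquinones. The one ring that is closed, six-membered ring A, arises in a formal (3+2+1) mode whose last event is a 6π electrocyclisation of the dienylketene held on the metal. No stereocentre is made: C1' of 11 is a spectator that bears a non-leaving silyl ether, and the two planar-chiral diastereomers of 12 collapse to one compound when the metal is oxidised off. The regioselectivity needed, CH to the carbene carbon and the branched carbon next to the CO-derived carbon, is secured by the steric rule for terminal alkynes, by the single free ortho position of 5 and, as a safety net, by the equal groups at C5 and C8, which make both regioisomeric naphthols give the same quinone 14. The chemoselectivity needed in the oxidation is secured by the free OH/OMe pair of ring A, which is oxidised before the bis-acetal ring B and whose quinone then deactivates ring B, while the isolated E-alkene and the tertiary alcohol do not react with the carbene complex at 55 °C.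

Step 8
Reactants: 14 2-[(1R,2E)-1-(tert-butyldimethylsilyloxy)-4-hydroxy-4-methylpent-2-en-1-yl]-5,8-bis(methoxymethoxy)naphthalene-1,4-dione
Product: 15 2-[(1R,2E)-1,4-dihydroxy-4-methylpent-2-en-1-yl]-5,8-bis(methoxymethoxy)naphthalene-1,4-dione
Conditions: HF·pyridine, pyridine, THF, 0 °C to rt
Reagents that add atoms: none
Why: Fluoride-driven desilylation in a pyridine-buffered medium breaks only the Si-O bond, so the acetals, the quinone, the tertiary allylic alcohol and the configuration at C1' are kept.

Step 9
Reactants: 15 2-[(1R,2E)-1,4-dihydroxy-4-methylpent-2-en-1-yl]-5,8-bis(methoxymethoxy)naphthalene-1,4-dione; 16 (R)-2-methylbutanoic acid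
Product: 17 (1R,2E)-1-[5,8-bis(methoxymethoxy)-1,4-dioxo-1,4-dihydronaphthalen-2-yl]-4-hydroxy-4-methylpent-2-en-1-yl (2R)-2-methylbutanoate
Conditions: DCC, DMAP (0.2 equiv), CH2Cl2, 0 °C to rt
Reagents that add atoms: none
Why: Steglich esterification acylates the secondary carbinol and leaves the hindered tertiary alcohol, keeps C1' because its C-O bond is not broken, and keeps the α-centre of the acid because neither strong base nor a ketene is involved.

Step 10
Reactants: 17 (1R,2E)-1-[5,8-bis(methoxymethoxy)-1,4-dioxo-1,4-dihydronaphthalen-2-yl]-4-hydroxy-4-methylpent-2-en-1-yl (2R)-2-methylbutanoate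
Product: 19 (1R,2E)-1-(5,8-dihydroxy-1,4-dioxo-1,4-dihydronaphthalen-2-yl)-4-hydroxy-4-methylpent-2-en-1-yl (2R)-2-methylbutanoate, via tris(trimethylsilyl) ether 18 (not isolated)
Conditions: Me3SiOTf, 2,2'-bipyridyl, MeCN, 0 °C to rt; then H2O, rt; 5% aq citric acid wash
Reagents that add atoms: none
Why: Cleavage of aryl methoxymethyl ethers by the Me3SiOTf/2,2'-bipyridyl pair runs through the aryl trimethylsilyl ethers under non-acidic conditions, so the ionisable allylic ester and the tertiary allylic alcohol (silylated in passing) should survive, and water then hydrolyses all three Si-O bonds without touching either stereocentre.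

Compound list
1 | hydroquinone | Oc1ccc(O)cc1 | starting material
2 | 1,4-bis(methoxymethoxy)benzene | COCOc1ccc(OCOC)cc1 | intermediate
3 | [2,5-bis(methoxymethoxy)phenyl]lithium | [Li]c1cc(OCOC)ccc1OCOC | intermediate
4 | lithium pentacarbonyl[2,5-bis(methoxymethoxy)benzoyl]chromate | [Li+].[O-]C(=[Cr])c1cc(OCOC)ccc1OCOC.[C-]#[O+].[C-]#[O+].[C-]#[O+].[C-]#[O+].[C-]#[O+] | intermediate
5 | pentacarbonyl{[2,5-bis(methoxymethoxy)phenyl](methoxy)methylidene}chromium | COC(=[Cr])c1cc(OCOC)ccc1OCOC.[C-]#[O+].[C-]#[O+].[C-]#[O+].[C-]#[O+].[C-]#[O+] | intermediate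
6 | 2-methylbut-3-en-2-ol | C=CC(C)(C)O | starting material
7 | (E)-but-2-enal | C/C=C/C=O | starting material
8 | (E)-4-hydroxy-4-methylpent-2-enal | O=C/C=C/C(C)(C)O | intermediate
9 | racemic (E)-2-methylhept-3-en-6-yne-2,5-diol | C#CC(O)/C=C/C(C)(C)O | intermediate
10 | (3E,5R)-2-methylhept-3-en-6-yne-2,5-diol | O[C@H](/C=C/C(C)(C)O)C#C | intermediate
11 | (3E,5R)-5-[(tert-butyldimethylsilyl)oxy]-2-methylhept-3-en-6-yn-2-ol | CC(C)(C)[Si](C)(C)O[C@H](/C=C/C(C)(C)O)C#C | intermediate
12 | tricarbonylchromium complex (η6 on the new ring) of naphthol 13 | CC(C)(C)[Si](C)(C)O[C@H](/C=C/C(C)(C)O)c1cc(OC)c2c(OCOC)ccc(OCOC)c2c1O.[Cr].[C-]#[O+].[C-]#[O+].[C-]#[O+] | intermediate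
13 | 2-[(1R,2E)-1-(tert-butyldimethylsilyloxy)-4-hydroxy-4-methylpent-2-en-1-yl]-4-methoxy-5,8-bis(methoxymethoxy)naphthalen-1-ol | CC(C)(C)[Si](C)(C)O[C@H](/C=C/C(C)(C)O)c1cc(OC)c2c(OCOC)ccc(OCOC)c2c1O | intermediate
14 | 2-[(1R,2E)-1-(tert-butyldimethylsilyloxy)-4-hydroxy-4-methylpent-2-en-1-yl]-5,8-bis(methoxymethoxy)naphthalene-1,4-dione | CC(C)(C)[Si](C)(C)O[C@H](/C=C/C(C)(C)O)C1=CC(=O)c2c(OCOC)ccc(OCOC)c2C1=O | intermediate
15 | 2-[(1R,2E)-1,4-dihydroxy-4-methylpent-2-en-1-yl]-5,8-bis(methoxymethoxy)naphthalene-1,4-dione | O[C@H](/C=C/C(C)(C)O)C1=CC(=O)c2c(OCOC)ccc(OCOC)c2C1=O | intermediate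
16 | (R)-2-methylbutanoic acid | CC[C@@H](C)C(=O)O | starting material
17 | (1R,2E)-1-[5,8-bis(methoxymethoxy)-1,4-dioxo-1,4-dihydronaphthalen-2-yl]-4-hydroxy-4-methylpent-2-en-1-yl (2R)-2-methylbutanoate | CC[C@@H](C)C(=O)O[C@H](/C=C/C(C)(C)O)C1=CC(=O)c2c(OCOC)ccc(OCOC)c2C1=O | intermediate
18 | (1R,2E)-1-[1,4-dioxo-5,8-bis(trimethylsilyloxy)-1,4-dihydronaphthalen-2-yl]-4-methyl-4-(trimethylsilyloxy)pent-2-en-1-yl (2R)-2-methylbutanoate | CC[C@@H](C)C(=O)O[C@H](/C=C/C(C)(C)O[Si](C)(C)C)C1=CC(=O)c2c(O[Si](C)(C)C)ccc(O[Si](C)(C)C)c2C1=O | intermediate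
19 | (1R,2E)-1-(5,8-dihydroxy-1,4-dioxo-1,4-dihydronaphthalen-2-yl)-4-hydroxy-4-methylpent-2-en-1-yl (2R)-2-methylbutanoate | CC[C@@H](C)C(=O)O[C@H](/C=C/C(C)(C)O)C1=CC(=O)c2c(O)ccc(O)c2C1=O | target

Total step count: 10. Longest linear sequence: 8 (steps 3 to 10).

Steps most likely to fail

Step 7.
- What may go wrong: the ortho acetal oxygen may chelate chromium after CO loss and slow alkyne uptake. Cyclisation without CO insertion, or oligomerisation of the terminal alkyne, may then take over. The acetals or the silyl ether may also be lost in the acidic oxidative work-up.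
- Fallback (from 11, back at 19): ring A is built in the methyl ether series, where this benzannulation has its closest precedent. The phenols are then freed by oxidation, not by acetal cleavage.
- Commercial 2-bromo-1,4-dimethoxybenzene is taken through Br/Li exchange (n-BuLi), Cr(CO)6 and Me3OBF4 to pentacarbonyl[(2,5-dimethoxyphenyl)(methoxy)methylidene]chromium F1.
- F1 and 11 (THF, 55 °C, then (NH4)2Ce(NO3)6) should give 2-[(1R,2E)-1-(tert-butyldimethylsilyloxy)-4-hydroxy-4-methylpent-2-en-1-yl]-5,8-dimethoxynaphthalene-1,4-dione F2.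
- HF·pyridine then gives the carbinol 2-[(1R,2E)-1,4-dihydroxy-4-methylpent-2-en-1-yl]-5,8-dimethoxynaphthalene-1,4-dione F3, and DCC/DMAP with 16 gives the 5,8-dimethoxy ester F4.
- Brief treatment with AgO and aqueous HNO3 in acetone demethylates ring B oxidatively to the naphthalene-1,4,5,8-tetraone ester F5, which Na2S2O4 in the work-up reduces to 19.

Step 10.
- What may go wrong: the doubly allylic ester or the tertiary allylic alcohol may ionise under the silyl triflate, and the tertiary silyl ether may be lost only in part.
- Fallback (from 14, back at 19): the order of events is changed so that the ester never meets a Lewis acid.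
- Compound 14 is freed of its acetals first (Me3SiOTf, 2,2'-bipyridyl, then H2O). This gives 2-[(1R,2E)-1-(tert-butyldimethylsilyloxy)-4-hydroxy-4-methylpent-2-en-1-yl]-5,8-dihydroxynaphthalene-1,4-dione F6.
- Buffered HF·pyridine gives 2-[(1R,2E)-1,4-dihydroxy-4-methylpent-2-en-1-yl]-5,8-dihydroxynaphthalene-1,4-dione F7.
- The route ends with a selective Steglich esterification of F7 with 16. The chelated peri-phenols and the tertiary alcohol should stay free, as is known for the acylation of 1'-hydroxyalkyl naphthazarins.

Step 5.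
- What may go wrong: the enzyme may discriminate poorly between the ethynyl and alkenyl groups, and half of the material is lost in any case.
- Fallback (from 9, back at 10): the racemate is deracemised by oxidation and reagent-controlled reduction.
- MnO2 in CH2Cl2 oxidises the doubly activated carbinol of 9 to (E)-6-hydroxy-6-methylhept-4-en-1-yn-3-one F8.
- A Midland reduction follows, with B-isopinocampheyl-9-borabicyclo[3.3.1]nonane made from (+)-α-pinene. This reagent treats the alkynyl group as the small substituent and gives R propargylic alcohols from 1-alkyn-3-ones, so it should deliver 10.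

Further compounds
F1 | step 7 | pentacarbonyl[(2,5-dimethoxyphenyl)(methoxy)methylidene]chromium | COC(=[Cr])c1cc(OC)ccc1OC.[C-]#[O+].[C-]#[O+].[C-]#[O+].[C-]#[O+].[C-]#[O+]
F2 | step 7 | 2-[(1R,2E)-1-(tert-butyldimethylsilyloxy)-4-hydroxy-4-methylpent-2-en-1-yl]-5,8-dimethoxynaphthalene-1,4-dione | CC(C)(C)[Si](C)(C)O[C@H](/C=C/C(C)(C)O)C1=CC(=O)c2c(OC)ccc(OC)c2C1=O
F3 | step 7 | 2-[(1R,2E)-1,4-dihydroxy-4-methylpent-2-en-1-yl]-5,8-dimethoxynaphthalene-1,4-dione | O[C@H](/C=C/C(C)(C)O)C1=CC(=O)c2c(OC)ccc(OC)c2C1=O
F4 | step 7 | (1R,2E)-1-(5,8-dimethoxy-1,4-dioxo-1,4-dihydronaphthalen-2-yl)-4-hydroxy-4-methylpent-2-en-1-yl (2R)-2-methylbutanoate | CC[C@@H](C)C(=O)O[C@H](/C=C/C(C)(C)O)C1=CC(=O)c2c(OC)ccc(OC)c2C1=O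
F5 | step 7 | (1R,2E)-4-hydroxy-4-methyl-1-(1,4,5,8-tetraoxo-1,4,5,8-tetrahydronaphthalen-2-yl)pent-2-en-1-yl (2R)-2-methylbutanoate | CC[C@@H](C)C(=O)O[C@H](/C=C/C(C)(C)O)C1=CC(=O)C2=C(C1=O)C(=O)C=CC2=O
F6 | step 10 | 2-[(1R,2E)-1-(tert-butyldimethylsilyloxy)-4-hydroxy-4-methylpent-2-en-1-yl]-5,8-dihydroxynaphthalene-1,4-dione | CC(C)(C)[Si](C)(C)O[C@H](/C=C/C(C)(C)O)C1=CC(=O)c2c(O)ccc(O)c2C1=O
F7 | step 10 | 2-[(1R,2E)-1,4-dihydroxy-4-methylpent-2-en-1-yl]-5,8-dihydroxynaphthalene-1,4-dione | O[C@H](/C=C/C(C)(C)O)C1=CC(=O)c2c(O)ccc(O)c2C1=O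
F8 | step 5 | (E)-6-hydroxy-6-methylhept-4-en-1-yn-3-one | C#CC(=O)/C=C/C(C)(C)O
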